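The amounts charged do not differ between the set-ups; the vessel and the timing do.

    starting material + catalyst ⇌ catalyst + intermediate (K1 = 0.89, k1 = 1.8 L mol⁻¹ h⁻¹)
    partner + catalyst + intermediate → catalyst + product (k2 = 10 L² mol⁻² h⁻¹)
    partner + precatalyst → catalyst + spent reagent (k3 = 0.43 L mol⁻¹ h⁻¹)

in all of them: partner 0.204 M; precatalyst 26 mM
- midnight: starting material 0.17 M; one stirred flow tank at steady state, fed with the mixture as stated, mean residence time 60.0 h
- noon: starting material 0.17 M; a closed flask charged with all of it at once and left for 20 h; time 20 h
- winter: starting material 0.17 M; one stirred flow tank at steady state, fed with the mixture as stated, mean residence time 20 h
- autumn: starting material 0.17 M (fed, over 20.0 h); all but starting material at the start; starting material goes in evenly over 20.0 h, the run ends at 20 h; time 20 h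

- the stated concentrations are those of everything mixed, before any reaction; amounts are the same in each set-up
- the feed brings no volume worth counting
- run time (noon): 20 h

* the set-up with the highest amount of intermediate at the outlet or at the end, in percent of the starting material put in ("none" if the first two lie within 2 percentage points) (midnight / noon / winter / autumn / none)
* amount of intermediate at the outlet or at the end, in percent of the starting material put in, midnight
* amount of intermediate at the outlet or at the end, in percent of the starting material put in, noon
* amount of intermediate at the outlet or at the end, in percent of the starting material put in, winter
* amount of intermediate at the outlet or at the end, in percent of the starting material put in, autumn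

The table gives the time constant of each event, taking partner at its charge and, in the lower rows, the whole charge of precatalyst as catalyst.

| Event | Time constant |
|---|---|
| precatalyst becomes catalyst | 11.4 h |
| starting material becomes intermediate | 21.4 h |
| intermediate falls back | 19.0 h |
| intermediate goes on to product | 18.9 h |

The top row is shorter than the closed run of 20 h, by a factor of 1.75, so catalyst is still arriving during that run, and the lower rows describe a flask in which the whole charge has become catalyst. The second row stands close to the run length, so starting material in noon is expected to be still present at the end of its 20 h.

The last two rows nearly coincide. Both rates carry catalyst and intermediate, so their quotient loses catalyst and time together. This quotient is the branch ratio β, the rate of falling back over the rate of going on, equal to the step-one rate constant over the equilibrium constant, k₂ and partner concentration: 0.991 at the charge. At the charge of partner, intermediate that leaves therefore goes on in half of cases.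

Step 3 does not touch starting material, so noon and autumn are reckoned to follow nearly one catalyst course while partner stays near its charge. Starting material in noon meets catalyst for 20 h, longer than the 10.0 h of the average dosed portion in autumn. The reckoning puts noon above autumn and stops there, without percentages.

The forecast gives 20.6% for midnight, 24.1% for noon, 18.5% for winter and 17.8% for autumn, and says: “Noon leads by more than 2 points”.

The simulation gives 20.6% for midnight, 24.0% for noon, 18.5% for winter and 17.6% for autumn, so noon stands highest.

In autumn at 14.5 h, intermediate falls back 1.1 times as fast as it goes on, close to the 0.991 reckoned from the charge, and at 20.0 h autumn holds 3.83% product beside 17.6% intermediate. The neighbour of autumn charged with 0.051 M partner starts from a β of 3.97, higher than the recipe's, and at 20.0 h it holds 9.41% intermediate and 0.158% product.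

The rate constants are invented, and the outcome is calculated.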